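**Strategy.** The nitrogen ring is cut at C3–C4 and C1–N2: C1, C8a, C4a and C4 on ring A are a latent ortho-quinodimethane, and C3=N2 is an acetaldehyde imine. The precursor is the complete biaryl, an ortho-methyl acetophenone in which the C4a methyl is the future C4, the acetyl carbon is C1 and C5 already carries the naphthyl group. Light converts it into a hydroxy-ortho-quinodimethane that is trapped by the (R)-tert-butanesulfinyl imine of acetaldehyde, so that one operation forms both bonds, closes the ring and sets C3. Because C1 arrives with its methyl group, acid alone then gives the C1=N2 imine.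

Key step: step 9

Assumption: the SMILES defines only C3. The hindered C5–C1' axis is not encoded, so the route forms it without control and aims at the (3S) compound, whose two atropo-diastereomers should be separable by chromatography at the end.

Remarks on the design (isoquinoline numbering, naphthalene atoms primed):
- **Dienol geometry.** The long-lived dienol is the isomer whose OH points away from the exocyclic CH2. Because C8 bears oxygen it outranks C4a, so the CIP descriptor in this substrate is (Z). It still corresponds to the E-type photoenol of simple ortho-methyl ketones, and 17 is drawn accordingly.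
- **Stereocentres formed.** The key step creates C3, which is kept, and C1, which is erased in step 10.
- **C8 methoxy group.** It is kept on purpose. It can accept a hydrogen bond from the outward OH, which should lengthen the life of the dienol and keep that OH away from the sulfinyl oxygen.
- **Internal triplet acceptor.** The dimethoxynaphthalene can take up the ketone triplet energy. Step 9 therefore uses narrow-band, high-flux 365 nm light, strict exclusion of oxygen and water, and a fivefold excess of the cheap imine.
- **Auxiliary.** Both antipodes are commercial, so an inverted sense of induction could be corrected without changing the route.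

**Step 1**
Reactants: 1 3,5-dimethoxytoluene
Product: 2 1-(2,4-dimethoxy-6-methylphenyl)ethanone
Conditions: Ac2O (1.5 equiv), Sc(OTf)3 (10 mol %), MeNO2, 50 °C
Reagents that add atoms: acetic anhydride, CC(=O)OC(C)=O
Why: Friedel–Crafts acylation goes to the position para to one methoxy group and ortho to the other (C2, equal to C6), which is less crowded than C4 between the two methoxy groups, and a catalytic metal triflate avoids the ortho-demethylation that stoichiometric AlCl3 can cause.

**Step 2**
Reactants: 2 1-(2,4-dimethoxy-6-methylphenyl)ethanone
Product: 3 1-(3-bromo-4,6-dimethoxy-2-methylphenyl)ethanone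
Conditions: NBS (1.0 equiv), MeCN, 0 °C to rt, dark
Reagents that add atoms: N-bromosuccinimide, O=C1CCC(=O)N1Br
Why: Electrophilic aromatic bromination favours the free position para to one methoxy and ortho to the other (future C5) over the one squeezed between both methoxy groups, and NBS in a polar solvent without initiator or acid should spare the acetyl and aryl methyl groups.

**Step 3**
Reactants: 4 2-bromoanisole
Product: 7 pentacarbonyl[methoxy(2-methoxyphenyl)methylidene]chromium, via 2-methoxyphenyllithium 5 (not isolated), via lithium acylchromate 6 (not isolated)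
Conditions: n-BuLi, Et2O, −78 °C; Cr(CO)6, 0 °C to rt; Me3OBF4, CH2Cl2, rt
Reagents that add atoms: hexacarbonylchromium Cr(CO)6, O=C=[Cr](=C=O)(=C=O)(=C=O)(=C=O)=C=O; trimethyloxonium tetrafluoroborate, C[O+](C)C.F[B-](F)(F)F
Why: Fischer carbene synthesis, in which bromine–lithium exchange, addition of the aryllithium to a CO ligand and O-methylation of the acylmetalate with a hard methylating agent form the standard entry to aryl(methoxy)carbene complexes.

**Step 4**
Reactants: 7 pentacarbonyl[methoxy(2-methoxyphenyl)methylidene]chromium; 8 propyne
Product: 10 4,5-dimethoxy-2-methylnaphthalen-1-ol, via naphthol Cr(CO)3 complex 9 (not isolated)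
Conditions: propyne (3 equiv), THF, 55 °C, sealed tube; then air, Et2O, rt, short filtration under argon
Reagents that add atoms: none
Why: Dötz benzannulation joins the carbene carbon (C4'), the alkyne carbons (C3', C2') and one CO ligand (C1') to the only free ortho carbon of the aryl group, and a terminal alkyne places its substituent next to the new hydroxyl, so the 4',5'-dimethoxy-2'-methyl pattern with a differentiated C1' oxygen should result.

**Step 5**
Reactants: 10 4,5-dimethoxy-2-methylnaphthalen-1-ol
Product: 11 4,5-dimethoxy-2-methylnaphthalen-1-yl trifluoromethanesulfonate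
Conditions: Tf2O, pyridine, CH2Cl2, 0 °C
Reagents that add atoms: trifluoromethanesulfonic anhydride, O=S(=O)(OS(=O)(=O)C(F)(F)F)C(F)(F)F
Why: O-Sulfonylation of the only free hydroxyl group turns the oxidation-prone naphthol at once into an air-stable pseudohalide at C1'.

**Step 6**
Reactants: 11 4,5-dimethoxy-2-methylnaphthalen-1-yl trifluoromethanesulfonate
Product: 12 2-(4,5-dimethoxy-2-methylnaphthalen-1-yl)-4,4,5,5-tetramethyl-1,3,2-dioxaborolane
Conditions: B2pin2, PdCl2(dppf) (5 mol %), KOAc, dioxane, 90 °C
Reagents that add atoms: bis(pinacolato)diboron, CC1(C)OB(OC1(C)C)B1OC(C)(C)C(C)(C)O1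
Why: Miyaura borylation, in which oxidative addition of the aryl triflate to zerovalent palladium and acetate-assisted transmetalation with the diboron reagent tolerate an ortho methyl group and aryl ethers.

**Step 7**
Reactants: 3 1-(3-bromo-4,6-dimethoxy-2-methylphenyl)ethanone; 12 2-(4,5-dimethoxy-2-methylnaphthalen-1-yl)-4,4,5,5-tetramethyl-1,3,2-dioxaborolane
Product: 13 1-[2,4-dimethoxy-6-methyl-5-(4,5-dimethoxy-2-methylnaphthalen-1-yl)phenyl]ethanone (racemic, configurationally stable axis)
Conditions: Pd(OAc)2 (5 mol %), SPhos (10 mol %), K3PO4, PhMe/H2O (10:1), 100 °C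
Reagents that add atoms: none
Why: Suzuki–Miyaura coupling with a bulky, electron-rich dialkylbiarylphosphine is the established answer to biaryls with four ortho substituents, aqueous phosphate should spare the hindered methyl ketone, and the C5–C1' axis forms as a racemate.

**Step 8**
Reactants: 14 (R)-tert-butanesulfinamide; 15 acetaldehyde
Product: 16 (R,E)-N-ethylidene-2-methylpropane-2-sulfinamide
Conditions: acetaldehyde (3 equiv), MgSO4, PPTS (5 mol %), CH2Cl2, rt
Reagents that add atoms: none
Why: Condensation of a sulfinamide with an unhindered aldehyde proceeds under mild acid catalysis with a drying agent, leaves the sulfur stereocentre untouched and gives the (E)-aldimine as the only stable geometry.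

**Step 9**
Reactants: 13 1-[2,4-dimethoxy-6-methyl-5-(4,5-dimethoxy-2-methylnaphthalen-1-yl)phenyl]ethanone; 16 (R,E)-N-ethylidene-2-methylpropane-2-sulfinamide
Product: 18 (3S)-2-[(R)-tert-butylsulfinyl]-6,8-dimethoxy-5-(4,5-dimethoxy-2-methylnaphthalen-1-yl)-1,3-dimethyl-1,2,3,4-tetrahydroisoquinolin-1-ol (both C1 epimers), via outward-OH dienol 17 (not isolated)
Conditions: 16 (5 equiv), hν (365 nm LED), 4 Å MS, degassed PhMe (0.05 M), 25 °C
Reagents that add atoms: none
Why: Proposed new method: excitation of the twisted aryl ketone, 1,5-hydrogen transfer from the C4a methyl group to the carbonyl oxygen and relaxation of the triplet biradical give dienol 17, whose electron-rich diene (C4=C4a–C8a=C1) adds across the electron-poor C3=N2 bond of 16 with recovery of the aromaticity of ring A. The closest known reaction types are photoenolisation/Diels–Alder trapping by electron-poor alkenes, capture of ketone photoenols by C=O heterodienophiles, light-triggered Mannich-type additions of 2-alkylbenzophenone photoenols to cyclic N-sulfonyl imines and aza-Diels–Alder reactions of ortho-quinodimethanes with activated imines, whereas an acyclic N-sulfinyl aldimine has not been shown as partner. The six-membered nitrogen ring closes by an intermolecular [4π+2π] cycloaddition, and a stepwise course (C3–C4 Mannich bond, then 6-exo-trig attack of N2 on C1) would end at the same compound. C3 is controlled by the sulfur stereocentre: in the s-cis conformer of the (E)-imine the tert-butyl group covers one face, bonding at the open face of the (R)-sulfinyl imine gives (3S), and the internal O–H···OMe bond to C8 keeps the dienol OH from pulling the sulfinyl oxygen out of that conformer. Regioselectivity requires the nucleophilic CH2 terminus C4 to meet the imine carbon C3, which the donor oxygen on C1 and the acceptor sulfinyl group on N2 both enforce, and chemoselectivity requires hydrogen abstraction from the benzylic methyl group (six-membered transition state, weak C–H bond) to outrun abstraction from the C8 methoxy group (seven-membered transition state). The C1 carbinol centre is erased in step 10 and the racemic axis is not part of the defined target, so that only the imine face matters.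

**Step 10**
Reactants: 18 (3S)-2-[(R)-tert-butylsulfinyl]-6,8-dimethoxy-5-(4,5-dimethoxy-2-methylnaphthalen-1-yl)-1,3-dimethyl-1,2,3,4-tetrahydroisoquinolin-1-ol
Product: 20 O-methylancistrocladinine, via dihydroisoquinolinium chloride 19 (not isolated)
Conditions: HCl (4 M in dioxane, 3 equiv), MeOH, 0 °C to rt; then aq NaOH, CH2Cl2
Reagents that add atoms: none
Why: Acid methanolysis of the S–N bond (standard sulfinamide cleavage) and loss of water from the C1 carbinolamine give the conjugated cyclic iminium salt, the C1 epimers and any ring-opened tautomer converge on it, and C3 has no pathway for epimerisation under these conditions.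

**Compound list**
1 | 3,5-dimethoxytoluene | Cc1cc(OC)cc(OC)c1 | starting material
2 | 1-(2,4-dimethoxy-6-methylphenyl)ethanone | COc1cc(C)c(C(C)=O)c(OC)c1 | intermediate
3 | 1-(3-bromo-4,6-dimethoxy-2-methylphenyl)ethanone | COc1cc(OC)c(Br)c(C)c1C(C)=O | intermediate
4 | 2-bromoanisole | COc1ccccc1Br | starting material
5 | 2-methoxyphenyllithium (formed in the flask) | [Li]c1ccccc1OC | intermediate
6 | lithium pentacarbonyl[(2-methoxyphenyl)(oxido)methylidene]chromate (formed in the flask) | [Li+].[O-]C(c1ccccc1OC)=[Cr](=C=O)(=C=O)(=C=O)(=C=O)=C=O | intermediate
7 | pentacarbonyl[methoxy(2-methoxyphenyl)methylidene]chromium | COC(c1ccccc1OC)=[Cr](=C=O)(=C=O)(=C=O)(=C=O)=C=O | intermediate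
8 | propyne | CC#C | starting material
9 | tricarbonyl(η6-4,5-dimethoxy-2-methylnaphthalen-1-ol)chromium, written as arene plus Cr(CO)3 fragment (formed in the flask) | Cc1cc(OC)c2c(OC)cccc2c1O.O=C=[Cr](=C=O)=C=O | intermediate
10 | 4,5-dimethoxy-2-methylnaphthalen-1-ol | Cc1cc(OC)c2c(OC)cccc2c1O | intermediate
11 | 4,5-dimethoxy-2-methylnaphthalen-1-yl trifluoromethanesulfonate | Cc1cc(OC)c2c(OC)cccc2c1OS(=O)(=O)C(F)(F)F | intermediate
12 | 2-(4,5-dimethoxy-2-methylnaphthalen-1-yl)-4,4,5,5-tetramethyl-1,3,2-dioxaborolane | Cc1cc(OC)c2c(OC)cccc2c1B1OC(C)(C)C(C)(C)O1 | intermediate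
13 | 1-[2,4-dimethoxy-6-methyl-5-(4,5-dimethoxy-2-methylnaphthalen-1-yl)phenyl]ethanone, racemic axis | COc1cc(OC)c(-c2c(C)cc(OC)c3c(OC)cccc23)c(C)c1C(C)=O | intermediate
14 | (R)-tert-butanesulfinamide | CC(C)(C)[S@@](=O)N | starting material
15 | acetaldehyde | CC=O | starting material
16 | (R,E)-N-ethylidene-2-methylpropane-2-sulfinamide | CC(C)(C)[S@@](=O)/N=C/C | intermediate
17 | hydroxy-ortho-quinodimethane of 13, OH syn to C8 and anti to the exocyclic CH2, CIP (Z) (formed in the flask) | C=C1C(-c2c(C)cc(OC)c3c(OC)cccc23)=C(OC)C=C(OC)/C1=C(\O)C | intermediate
18 | (3S)-2-[(R)-tert-butylsulfinyl]-6,8-dimethoxy-5-(4,5-dimethoxy-2-methylnaphthalen-1-yl)-1,3-dimethyl-1,2,3,4-tetrahydroisoquinolin-1-ol, C1 epimers | COc1cc(OC)c(-c2c(C)cc(OC)c3c(OC)cccc23)c2c1C(C)(O)N([S@](=O)C(C)(C)C)[C@@H](C)C2 | intermediate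
19 | (3S)-6,8-dimethoxy-5-(4,5-dimethoxy-2-methylnaphthalen-1-yl)-1,3-dimethyl-3,4-dihydroisoquinolin-2-ium chloride (formed in the flask) | COc1cc(OC)c(-c2c(C)cc(OC)c3c(OC)cccc23)c2c1C(C)=[NH+][C@@H](C)C2.[Cl-] | intermediate
20 | O-methylancistrocladinine, (3S)-6,8-dimethoxy-5-(4,5-dimethoxy-2-methylnaphthalen-1-yl)-1,3-dimethyl-3,4-dihydroisoquinoline | COc1cc(OC)c(-c2c(C)cc(OC)c3c(OC)cccc23)c2c1C(C)=N[C@@H](C)C2 | target

**Total step count:** 10. **Longest linear sequence:** 7 steps (steps 3, 4, 5, 6, 7, 9, 10, from 2-bromoanisole).

**Steps most likely to fail**

1. **Step 9.**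
   - *What may go wrong: energy drain.* The ketone triplet may pass its energy to the directly attached dimethoxynaphthalene, whose triplet should lie well below it, before the hydrogen shift occurs. This wastes photons rather than material but lengthens irradiation and gives slow side reactions more room.
   - *What may go wrong: slow capture.* Reketonisation, or four-ring closure of the dienol (which warming should reverse), may outrun bimolecular capture at a CH2 terminus flanked by the naphthyl group.
   - *What may go wrong: weak facial bias.* The facial bias of the sulfinyl group may be weak.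
   - *Fallback (known carbanion chemistry, nitrogen ring first and biaryl bond last).* It sets out from 1 and also uses 16 and 12. Electrophilic cyanation of 1 (ClSO2NCO, then DMF) gives 2,4-dimethoxy-6-methylbenzonitrile F1. Lateral deprotonation with LDA in THF at −78 °C and addition to imine 16 should give (R)-N-[(2S)-1-(2-cyano-3,5-dimethoxyphenyl)propan-2-yl]-2-methylpropane-2-sulfinamide F2. The open transition state expected for a lithium carbanion in THF favours this isomer, and its diastereomers are separable sulfinamides. Excess MeLi adds to the nitrile, and methanolic HCl then removes the auxiliary and closes the ring by transimination to (S)-6,8-dimethoxy-1,3-dimethyl-3,4-dihydroisoquinoline F3. Bromination of its salt (NBS, TFA, 0 °C) para to the C8 methoxy group gives (S)-5-bromo-6,8-dimethoxy-1,3-dimethyl-3,4-dihydroisoquinoline F4. Suzuki–Miyaura coupling of F4 with 12 under the conditions of step 7 comes back to the route at 20.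

2. **Step 7.**
   - *What may go wrong.* Transmetalation may be slow at a coupling with four ortho substituents. The electron-rich naphthylboronate may suffer protodeboronation. The methyl ketone may compete through palladium-catalysed α-arylation.
   - *Fallback (exchange of the roles of the partners).* It sets out from 3. Miyaura borylation (B2pin2, Pd(OAc)2, SPhos, KOAc, dioxane, 100 °C) gives 1-[4,6-dimethoxy-2-methyl-3-(4,4,5,5-tetramethyl-1,3,2-dioxaborolan-2-yl)phenyl]ethanone F5. Coupling F5 directly with triflate 11 (Pd(OAc)2, SPhos, K3PO4, PhMe/H2O) comes back at 13, and step 6 is then not needed.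

3. **Step 4.**
   - *What may go wrong.* The very electron-rich naphthol may be oxidised during demetalation and handling, and volatile propyne may be lost before the benzannulation is complete.
   - *Fallback (the free naphthol is never liberated).* It sets out from 7 and 8. The benzannulation is run as before to 9. Before any contact with air, 2,6-lutidine and Tf2O are added at −78 °C to give tricarbonyl(η6-4,5-dimethoxy-2-methylnaphthalen-1-yl trifluoromethanesulfonate)chromium F6. Only this robust triflate complex is then demetalated in air, which comes back to the route at 11 and removes step 5.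

**Further compounds**
F1 | step 9 | 2,4-dimethoxy-6-methylbenzonitrile | COc1cc(C)c(C#N)c(OC)c1
F2 | step 9 | (R)-N-[(2S)-1-(2-cyano-3,5-dimethoxyphenyl)propan-2-yl]-2-methylpropane-2-sulfinamide | COc1cc(OC)c(C#N)c(C[C@H](C)N[S@](=O)C(C)(C)C)c1
F3 | step 9 | (S)-6,8-dimethoxy-1,3-dimethyl-3,4-dihydroisoquinoline | COc1cc(OC)c2c(c1)C[C@H](C)N=C2C
F4 | step 9 | (S)-5-bromo-6,8-dimethoxy-1,3-dimethyl-3,4-dihydroisoquinoline | COc1cc(OC)c2c(c1Br)C[C@H](C)N=C2C
F5 | step 7 | 1-[4,6-dimethoxy-2-methyl-3-(4,4,5,5-tetramethyl-1,3,2-dioxaborolan-2-yl)phenyl]ethanone | COc1cc(OC)c(B2OC(C)(C)C(C)(C)O2)c(C)c1C(C)=O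
F6 | step 4 | tricarbonyl(η6-4,5-dimethoxy-2-methylnaphthalen-1-yl trifluoromethanesulfonate)chromium | Cc1cc(OC)c2c(OC)cccc2c1OS(=O)(=O)C(F)(F)F.O=C=[Cr](=C=O)=C=O
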